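**Retrosynthetic overview**

1. The coumarin ring is closed last (step 7): a Knoevenagel condensation with lactonisation joins the two polyketide halves, a salicylaldehyde and the CH2 of a dihydropyranone-6-acetate. The benzene ring is bought, and both side-chain centres come from an aryllithium and (2R,3R)-2,3-dimethyloxirane.
2. The dihydropyranone comes from a 4-methoxy-5,6-dihydropyran-2-one with the same six ring atoms, by acetate-enolate addition and acid-induced 1,3-carbonyl transposition (step 2).
3. Key disconnection (step 1): that lactone is assembled in one flask from four small pieces, with acetylene as a two-carbon linchpin. Its carbons become C-4 and C-5 of the dihydropyranone, so the step forms C-3–C-4 (to the CH2 of (S)-propylene oxide) and C-5–C-6 (to the carbonyl carbon of methyl chloroformate); methoxide then folds the chain into the ring.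
4. Enabling feature: in the dihydropyranone ring the unit O-1–C-6=C-5–C-4(=O) is a vinylogous ester, i.e. the hydrated form of a C-4≡C-5 triple bond next to an acyl-level C-6. O-1 sits on C-2, two carbons from C-4, exactly where opening of a methyl-substituted epoxide by an acetylide leaves it.
5. Ring order: lactone ring (step 1), its conversion into the dihydropyran-4-one (step 2), coumarin lactone ring (step 7).

Key step: step 1

Remark: the salicylaldehyde made in step 6 is drawn in its open form; because of the side-chain hydroxyl it is expected to equilibrate with a cyclic lactol, which should react through the open form in step 7.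

**Route**

Step 1
Reactants: 1 acetylene; 2 (S)-2-methyloxirane ((S)-propylene oxide); 3 methyl chloroformate
Product: 8 (6S)-4-methoxy-6-methyl-5,6-dihydro-2H-pyran-2-one, via lithium acetylide 4 (not isolated), via lithium (S)-pent-4-yn-2-olate 5 (not isolated), via carbonate ynoate 6 (not isolated), via (E)-methoxy enoate 7 (not isolated)
Conditions: HC≡CH, n-BuLi, THF, −78 °C; BF3·OEt2, then 2, −78 °C; n-BuLi, −78 °C; 3, −78 to 0 °C; NaOMe, MeOH, 0 °C to rt
Reagents that add atoms: methanol (as NaOMe in MeOH), CO
Why: Monolithium acetylide, activated by BF3·OEt2, should open (S)-propylene oxide by SN2 attack at the unsubstituted CH2 (BF3-promoted alkynylation of an epoxide), which makes C-4–C-5 of the lactone (later C-3–C-4 of the dihydropyranone); the second terminus of the same C2 unit is then lithiated and C-acylated by methyl chloroformate (acetylide carboxylation), which makes C-2–C-3 of the lactone (later C-5–C-6 of the dihydropyranone). Methoxide should then remove the O-carbonate, add reversibly to the ynoate (oxa-Michael addition), and the E-enoate, the only isomer with the hydroxyalkyl chain cis to the ester, should lactonise. The closest known reaction type is the conversion of 5-hydroxyalk-2-ynoates into 4-methoxy-5,6-dihydropyran-2-ones with NaOMe in MeOH; here the ynoate is built in the same flask around acetylene instead of from a three-carbon propiolate. The single ring closes by 6-exo-trig acyl substitution of the C-6 alkoxide on the ester carbonyl, after the methoxide addition has set the cis geometry. No stereocentre is created: C-6 comes unchanged from (S)-propylene oxide because only its CH2 carbon is attacked. The step needs regioselective epoxide opening (secured by SN2 attack at the primary carbon at −78 °C) and one reaction at each acetylene terminus in turn (secured by keeping LiC≡CH at −78 °C, purging excess acetylene, and lithiating the second terminus only after the first bond is made).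

Step 2
Reactants: 8 (6S)-4-methoxy-6-methyl-5,6-dihydro-2H-pyran-2-one; 9 methyl acetate
Product: 12 methyl 2-[(2S)-2-methyl-4-oxo-3,4-dihydro-2H-pyran-6-yl]acetate, via methyl lithioacetate 10 (not isolated), via lithium hemiketalate 11 (not isolated)
Conditions: LiN(i-Pr)2, 9, THF, −78 °C; then 8, −78 °C; then 1 M HCl, THF, rt
Reagents that add atoms: water, O
Why: Claisen-type 1,2-addition of the ester enolate to the lactone carbonyl should give a hemiketal that aqueous acid ionises to a methoxy-stabilised oxocarbenium ion, water then adds at C-4 and methanol leaves (Stork–Danheiser-type 1,3-carbonyl transposition of a vinylogous ester), so the ring oxygen stays on the former lactone carbon, now C-6 of the dihydropyranone, and the stereocentre is not touched.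

Step 3
Reactants: 13 5-bromo-1,3-dimethoxy-2-methylbenzene
Product: 15 1-bromo-3,5-dimethoxy-2,4-dimethylbenzene, via aryllithium 14 (not isolated)
Conditions: lithium 2,2,6,6-tetramethylpiperidide, THF, −78 °C; MeI, −78 °C to rt
Reagents that add atoms: iodomethane, CI
Why: Directed ortho-lithiation: the two equivalent ring C–H positions are flanked by OMe (coordination) and Br (inductive acidification), the hindered amide should remove one of them at −78 °C, where the ortho-bromoaryllithium does not yet lose LiBr, and iodomethane alkylates it (SN2); no stereocentre is formed.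

Step 4
Reactants: 15 1-bromo-3,5-dimethoxy-2,4-dimethylbenzene; 16 (2R,3R)-2,3-dimethyloxirane
Product: 18 (2R,3R)-3-(3,5-dimethoxy-2,4-dimethylphenyl)butan-2-ol, via aryllithium 17 (not isolated)
Conditions: n-BuLi, THF, −78 °C; BF3·OEt2, 16, −78 °C
Reagents that add atoms: none
Why: Bromine–lithium exchange followed by BF3-promoted SN2 opening of the trans-epoxide by the aryllithium: backside attack inverts the attacked carbon and leaves the other untouched, so the C2-symmetric (2R,3R)-epoxide should give only the (2R,3R)-3-arylbutan-2-ol, and both side-chain stereocentres are set by the reagent.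

Step 5
Reactants: 18 (2R,3R)-3-(3,5-dimethoxy-2,4-dimethylphenyl)butan-2-ol
Product: 19 5-[(2R,3R)-3-hydroxybutan-2-yl]-2,4-dimethylbenzene-1,3-diol
Conditions: BBr3, CH2Cl2, −78 to 0 °C; then H2O
Reagents that add atoms: none
Why: Lewis acid cleavage of both aryl methyl ethers (BBr3 demethylation) should proceed at or below 0 °C, where the secondary alcohol is only held as a borate ester and is returned on hydrolysis with its configuration; no stereocentre is formed.

Step 6
Reactants: 19 5-[(2R,3R)-3-hydroxybutan-2-yl]-2,4-dimethylbenzene-1,3-diol
Product: 20 2,4-dihydroxy-6-[(2R,3R)-3-hydroxybutan-2-yl]-3,5-dimethylbenzaldehyde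
Conditions: MgCl2, Et3N, (CH2O)n, MeCN, reflux; 1 M HCl work-up
Reagents that add atoms: paraformaldehyde (formaldehyde), C=O
Why: Magnesium-phenoxide-directed ortho-formylation (Casnati–Skattebøl reaction) can only occur at the single free ring position, ortho to one hydroxyl, with formaldehyde as C1 source and hydride acceptor; no stereocentre is formed.

Step 7
Reactants: 20 2,4-dihydroxy-6-[(2R,3R)-3-hydroxybutan-2-yl]-3,5-dimethylbenzaldehyde; 12 methyl 2-[(2S)-2-methyl-4-oxo-3,4-dihydro-2H-pyran-6-yl]acetate
Product: 22 7-hydroxy-5-[(2R,3R)-3-hydroxybutan-2-yl]-6,8-dimethyl-3-[(2S)-2-methyl-4-oxo-3,4-dihydro-2H-pyran-6-yl]-2H-chromen-2-one (CNP0291478.2), via arylidene ester 21 (not isolated)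
Conditions: piperidine (cat.), AcOH (cat.), MeCN, 50 °C
Reagents that add atoms: none
Why: Knoevenagel condensation of the CH2 of 12 (α to the ester and vinylogous to the ring ketone) with the aldehyde, then lactonisation of the ortho-phenol onto the methyl ester, should close the coumarin as in the formation of 3-acylcoumarins from salicylaldehydes and β-keto esters, reversible amine addition equilibrating the alkene geometry; no stereocentre is formed and the buffered catalyst at moderate temperature should spare the three existing ones.

**Compound list**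

1 | acetylene | C#C | starting material
2 | (S)-2-methyloxirane | C[C@H]1CO1 | starting material
3 | methyl chloroformate | COC(=O)Cl | starting material
4 | lithium acetylide | [Li+].[C-]#C | intermediate
5 | lithium (S)-pent-4-yn-2-olate (as BF3 adduct) | C#CC[C@H](C)[O-].[Li+] | intermediate
6 | methyl (5S)-5-[(methoxycarbonyl)oxy]hex-2-ynoate | COC(=O)C#CC[C@H](C)OC(=O)OC | intermediate
7 | methyl (2E,5S)-5-hydroxy-3-methoxyhex-2-enoate | C[C@H](O)C/C(OC)=C\C(=O)OC | intermediate
8 | (6S)-4-methoxy-6-methyl-5,6-dihydro-2H-pyran-2-one | COC1=CC(=O)O[C@@H](C)C1 | intermediate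
9 | methyl acetate | CC(=O)OC | starting material
10 | methyl lithioacetate (lithium enolate of methyl acetate) | C=C([O-])OC.[Li+] | intermediate
11 | lithium (6S)-4-methoxy-2-(2-methoxy-2-oxoethyl)-6-methyl-5,6-dihydro-2H-pyran-2-olate (hemiketal adduct, C-2 epimers) | COC(=O)CC1([O-])C=C(OC)C[C@H](C)O1.[Li+] | intermediate
12 | methyl 2-[(2S)-2-methyl-4-oxo-3,4-dihydro-2H-pyran-6-yl]acetate | COC(=O)CC1=CC(=O)C[C@H](C)O1 | intermediate
13 | 5-bromo-1,3-dimethoxy-2-methylbenzene | COc1cc(Br)cc(OC)c1C | starting material
14 | (6-bromo-2,4-dimethoxy-3-methylphenyl)lithium | COc1cc(Br)c([Li])c(OC)c1C | intermediate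
15 | 1-bromo-3,5-dimethoxy-2,4-dimethylbenzene | COc1cc(Br)c(C)c(OC)c1C | intermediate
16 | (2R,3R)-2,3-dimethyloxirane | C[C@H]1O[C@@H]1C | starting material
17 | (3,5-dimethoxy-2,4-dimethylphenyl)lithium | COc1cc([Li])c(C)c(OC)c1C | intermediate
18 | (2R,3R)-3-(3,5-dimethoxy-2,4-dimethylphenyl)butan-2-ol | COc1cc([C@@H](C)[C@@H](C)O)c(C)c(OC)c1C | intermediate
19 | 5-[(2R,3R)-3-hydroxybutan-2-yl]-2,4-dimethylbenzene-1,3-diol | Cc1c(O)cc([C@@H](C)[C@@H](C)O)c(C)c1O | intermediate
20 | 2,4-dihydroxy-6-[(2R,3R)-3-hydroxybutan-2-yl]-3,5-dimethylbenzaldehyde | Cc1c(O)c(C)c(O)c(C=O)c1[C@@H](C)[C@@H](C)O | intermediate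
21 | methyl 3-{2,4-dihydroxy-6-[(2R,3R)-3-hydroxybutan-2-yl]-3,5-dimethylphenyl}-2-[(2S)-2-methyl-4-oxo-3,4-dihydro-2H-pyran-6-yl]prop-2-enoate (alkene geometry not fixed) | COC(=O)C(=Cc1c(O)c(C)c(O)c(C)c1[C@@H](C)[C@@H](C)O)C1=CC(=O)C[C@H](C)O1 | intermediate
22 | 7-hydroxy-5-[(2R,3R)-3-hydroxybutan-2-yl]-6,8-dimethyl-3-[(2S)-2-methyl-4-oxo-3,4-dihydro-2H-pyran-6-yl]-2H-chromen-2-one | Cc1c(O)c(C)c2oc(=O)c(C3=CC(=O)C[C@H](C)O3)cc2c1[C@@H](C)[C@@H](C)O | target

Total step count: 7. Longest linear sequence: 5 steps (steps 3, 4, 5, 6, 7).

**Steps most likely to fail**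

Step 1. The control over the two termini of acetylene may be lost: monolithium acetylide can disproportionate to dilithium acetylide on warming, residual acetylide can be carboxylated as well, and the boron-ate species may consume the second base so that carboxylation stays incomplete. The fallback uses a three-carbon propiolate instead of the two-carbon linchpin; it sets out from 2 and comes back at 8. Methyl propiolate is lithiated (n-BuLi, THF, −78 °C) and added to 2 in the presence of BF3·OEt2, which should give methyl (5S)-5-hydroxyhex-2-ynoate F1. NaOMe in MeOH should then convert it into 8 by the same methoxide addition and lactonisation.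

Step 2. Proton transfer may compete with addition: deprotonation at C-5 of the lactone followed by β-elimination of the ring carboxylate would open the ring, and conjugate addition–elimination at C-4 would displace the methoxy group. The fallback replaces the direct lactone addition by an open-chain acylation; it sets out from 8 and comes back at 12. Aminolysis of 8 with the chloromagnesium amide of N,O-dimethylhydroxylamine (MeNHOMe·HCl, i-PrMgCl, THF) should give the Weinreb amide (2E,5S)-5-hydroxy-N,3-dimethoxy-N-methylhex-2-enamide F2. Addition of methyl lithioacetate, which stops at the chelated tetrahedral stage, should give methyl (4E,7S)-7-hydroxy-5-methoxy-3-oxooct-4-enoate F3 after work-up, and dilute HCl should cyclise it to 12 with loss of methanol.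

Step 7. The side-chain hydroxyl may capture the aldehyde carbon, so that the condensation product stays as a cyclic ether (isochroman) and does not dehydrate to the coumarin. The amine may also open the dihydropyranone or epimerise its C-2 by a retro-oxa-Michael reaction. The fallback blocks the side-chain hydroxyl and ends under acid; it sets out from 19 and comes back at 22. All three hydroxyls are silylated (TBSCl, imidazole, DMF) to the tris-silyl ether of 19 F4, and K2CO3 in MeOH should cleave the two aryl silyl ethers to 5-[(2R,3R)-3-{[tert-butyl(dimethyl)silyl]oxy}butan-2-yl]-2,4-dimethylbenzene-1,3-diol F5. Formylation as in step 6 should give the open salicylaldehyde 6-[(2R,3R)-3-{[tert-butyl(dimethyl)silyl]oxy}butan-2-yl]-2,4-dihydroxy-3,5-dimethylbenzaldehyde F6. Condensation with 12 (ethylenediammonium diacetate, MeCN, rt) should give the silyl ether of the target F7, and HF·pyridine in THF should release 22.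

**Further compounds**

F1 | step 1 | methyl (5S)-5-hydroxyhex-2-ynoate | C[C@H](O)CC#CC(=O)OC
F2 | step 2 | (2E,5S)-5-hydroxy-N,3-dimethoxy-N-methylhex-2-enamide | C[C@H](O)C/C(OC)=C\C(=O)N(C)OC
F3 | step 2 | methyl (4E,7S)-7-hydroxy-5-methoxy-3-oxooct-4-enoate | C[C@H](O)C/C(OC)=C\C(=O)CC(=O)OC
F4 | step 7 | tert-butyl{[(2R,3R)-3-(3,5-bis{[tert-butyl(dimethyl)silyl]oxy}-2,4-dimethylphenyl)butan-2-yl]oxy}dimethylsilane | Cc1c(O[Si](C)(C)C(C)(C)C)cc([C@@H](C)[C@@H](C)O[Si](C)(C)C(C)(C)C)c(C)c1O[Si](C)(C)C(C)(C)C
F5 | step 7 | 5-[(2R,3R)-3-{[tert-butyl(dimethyl)silyl]oxy}butan-2-yl]-2,4-dimethylbenzene-1,3-diol | Cc1c(O)cc([C@@H](C)[C@@H](C)O[Si](C)(C)C(C)(C)C)c(C)c1O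
F6 | step 7 | 6-[(2R,3R)-3-{[tert-butyl(dimethyl)silyl]oxy}butan-2-yl]-2,4-dihydroxy-3,5-dimethylbenzaldehyde | Cc1c(O)c(C)c(O)c(C=O)c1[C@@H](C)[C@@H](C)O[Si](C)(C)C(C)(C)C
F7 | step 7 | 5-[(2R,3R)-3-{[tert-butyl(dimethyl)silyl]oxy}butan-2-yl]-7-hydroxy-6,8-dimethyl-3-[(2S)-2-methyl-4-oxo-3,4-dihydro-2H-pyran-6-yl]-2H-chromen-2-one | Cc1c(O)c(C)c2oc(=O)c(C3=CC(=O)C[C@H](C)O3)cc2c1[C@@H](C)[C@@H](C)O[Si](C)(C)C(C)(C)C
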